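**Numbering used throughout** (fixed from the steps): 1 hexane-3,4-dione; 2 benzyloxy enone; 3 dimethyl malonate; 4 Michael adduct; 5 cyclohexanedione ester; 6 bromo keto ester; 7 ring B resorcinol benzyl ether; 8 its bis-MOM ether; 9 ring B phenol; 10 methyl orsellinate; 11 formylated ester; 12 its bis-MOM ether; 13 ring A acid; 14 acid chloride; 15 protected depside; 16 target. MOM = methoxymethyl.

## Analysis of the target

The target 16 is a depside: two benzene rings joined by one aryl ester, with no stereocentre, so every difficulty is one of regiochemistry and chemoselectivity. Ring A (carbons C1' to C6': C1' carries the ester carbonyl, C2' methyl, C3' hydrogen, C4' hydroxyl, C5' formyl, C6' hydroxyl) is a 3-formylorsellinoyl unit; ring B (B1 CO2Me, B2 methyl, B3 acyloxy, B4 hydroxyl, B5 methyl, B6 hydroxyl) is hexasubstituted. The sensitive groups are the aldehyde between two phenols, the methyl ester and above all the aryl ester: it has a free hydroxyl next door at B4 (acyl shift from B3 to B4 under base), and its salicylate-type acyl part is readily attacked by alcohols and bases. Three things make the synthesis hard: ring B has no free position and cannot be built up by successive aromatic substitutions; only B3 of its three oxygens may be acylated although B3 and B4 are neighbours; and the ester has to be made from a di-ortho-substituted acid and a di-ortho-substituted phenol. The strategy rests on the pattern B4–O / B5–Me / B6–O / B1–CO2Me of ring B, which is the aromatised form of a 2-methylcyclohexane-1,3-dione-4-carboxylate, the product of a malonate–enone annulation. In that annulation B3 is the α-carbon of the enone, so the B3 oxygen can be carried in as an enol ether and differs from the B4 and B6 oxygens (which begin as carbonyl groups) from the moment ring B exists.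

## Retrosynthetic reasoning

**16 ⇒ 15.** The four phenolic hydroxyls are masked as MOM acetals. They must be covered while the ester is made, because B4–OH would compete with B3–OH and the ring A phenols would self-acylate. One acid-labile class is used so that one final step removes all four. Acid is chosen over base because base would move the acyl group to B4–O or cleave the depside.

**15 ⇒ 9 + 13.** The C(=O)–O(B3) bond is cut. It is the only bond between the rings and a heteroatom bond, so the cut divides the molecule into two benzenoid halves of similar size. The forward reaction must acylate a phenol flanked by methyl and an acetal with an acid flanked by methyl and an acetal; this is planned through the acid chloride 14 and the phenoxide of 9.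

**13 ⇒ 12 ⇒ 11 ⇒ 10.** Ring A is not built: methyl orsellinate (10) already has the carboxyl carbon, the methyl group and both oxygens in place. The only C–C bond cut is C5'–CHO, the position between the two oxygens. The forward formylation must prefer this carbon over the one next to the methyl group; it is done on the cheap ester 10, where a minor isomer can still be removed.

**9 ⇒ 8 ⇒ 7.** These are protecting-group changes on ring B. The B3 oxygen must be the only free one at the coupling stage, so it carries a benzyl group (removed by hydrogenolysis) while B4 and B6 carry MOM groups (stable to hydrogenolysis). No selective protection is needed, because in 7 the B3 oxygen is already an ether and only B4 and B6 are free.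

**7 ⇒ 5.** The resorcinol is traced back to its dihydro form, the cyclohexane-1,3-dione 5. Two hydrogens are added in the retrosynthetic sense (B2 and B3 become sp3). This gives a non-aromatic ring that already holds all six substituents and can be assembled by enolate chemistry; the forward step is a dehydrogenation that must leave the benzyl ether in place.

**5 ⇒ 2 + 3 (key disconnection).** B1–B2 and B5–B6 are cut. Dimethyl malonate (3) supplies B1, B6 and the ester carbon. The enone 2 supplies B2 to B5, both methyl groups and the B3 oxygen. These two bonds are chosen because they are the bonds of a conjugate addition followed by a Claisen condensation, and because they leave the B3 oxygen on the enone α-carbon, so no C–O bond has to be made on a crowded ring later. The forward reaction must add at the β-carbon before any acylation occurs, and must close from the ethyl ketone side.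

**2 ⇒ 1.** The O–CH2Ph bond is cut, which leads to the symmetrical α-diketone 1. Because 1 is symmetrical, either enolate gives the same enol ether, and the only selectivity needed is O- over C-alkylation.

## Alternatives that were turned down

Alternative 1: ring B by cycloaddition of a silyloxyfuran.
- Disconnection: B2–B3 and B1–B6.
- Forward reaction: 4-(benzyloxy)-3-methyl-2-(tert-butyldimethylsilyloxy)furan A2 and methyl but-2-ynoate A3 combine in a [4+2] cycloaddition. The oxygen-bridged adduct opens at the silyloxy bridgehead and tautomerises to methyl 4-(benzyloxy)-2-(tert-butyldimethylsilyloxy)-5-hydroxy-3,6-dimethylbenzoate A1.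
- For it: the regiochemistry is built in, since the nucleophilic C5 of A2 pairs with the β-carbon of A3. The ring is aromatic at once. In A1 the B3 hydroxyl is free while B4 and B6 carry two different groups. On these points it is stronger than the chosen route, which needs a dehydrogenation, a double protection and a hydrogenolysis (steps 3 to 5) to reach the same situation.
- Against it: A2 is a very electron-rich, hydrolytically labile diene that itself needs several steps from a tetronate. A3 is a β-substituted, weakly activated dienophile, so heat or a Lewis acid would be needed, and under either A2 is more likely to transfer its silyl group or add in an open-chain vinylogous fashion than to cycloadd. Later removal of the B4 benzyl group of A1 by hydrogenolysis would also have to spare the aldehyde.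
- Comparison: the chosen route is about three operations longer for ring B than a route through A1, but uses classical enolate chemistry on cheap, stable materials and puts its risk on one reversible annulation that has a thermodynamic sink.

Alternative 2: ring A by Danheiser benzannulation.
- Disconnection: C5'–C6', C3'–C4' and C1'–C6'.
- Forward reaction: irradiation of benzyl (E)-5-diazo-3-methyl-4-oxopent-2-enoate A5 expels dinitrogen and, by Wolff rearrangement, leaves a vinylketene. [2+2] Addition of the silyloxyalkyne (3,3-dimethoxyprop-1-yn-1-yl)oxy-tri(propan-2-yl)silane A6 gives a 4-vinylcyclobutenone, which opens to a dienylketene and recloses in a 6π electrocyclisation to benzyl 3-(dimethoxymethyl)-2-hydroxy-6-methyl-4-(triisopropylsilyloxy)benzoate A4.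
- For it: in A4 the position of every substituent follows from the mechanism, so there is no formylation regiochemistry to control. A4 carries the acid as a benzyl ester and the aldehyde as an acetal, so the hindered ester hydrolysis of step 8 is avoided. On both points it is stronger than the chosen route.
- Against it: it spends its effort on the easy ring. Ring A is available from 10 in one C–C bond-forming step, whereas A5 (a diazoketone carrying an acrylate, prone to intramolecular dipolar chemistry) and A6 each need a multistep preparation, and the photochemical step is hard to scale. Ring B, the difficult ring, is left unsolved by A4.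
- Comparison: the chosen route takes ring A from an inexpensive aromatic compound and builds ring B, where the difficulty lies; its cost is that regiochemistry and ester cleavage on ring A must be handled by conventional means, which a route through A4 would not need.

Alternative 3: biomimetic aldol aromatisation of a polyketide ester.
- Disconnection: C1'–C2', with ring A built on the finished ring B ester.
- Forward reaction: in methyl 2,4-bis(benzyloxy)-3,6-dimethyl-5-[(3,5,7-trioxooctanoyl)oxy]benzoate A8 the C2 methylene of the triketo chain adds to the C7 carbonyl in an intramolecular aldol reaction. Loss of water and enolisation of the two remaining ketones then deliver methyl 2,4-bis(benzyloxy)-5-(2,4-dihydroxy-6-methylbenzoyloxy)-3,6-dimethylbenzoate A7.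
- For it: the ester bond of A8 is made with an unhindered acyl chain before ring A exists, so the doubly hindered esterification of step 9 never arises. On this point it is clearly stronger.
- Against it: A8 is an aryl ester of a polyketo acid and has a good leaving group on chain C1. Claisen-type closure or lactonisation to a pyranone with expulsion of the ring B phenoxide therefore competes with the desired aldol. The formyl group would have to be introduced on A7 at the end, with the same regiochemical question as in step 6 but on a precious intermediate and next to benzyl ethers that Lewis acids may remove. A ring B phenol with differentiated oxygens is still required to prepare A8, so the problem the chosen route solves remains.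
- Comparison: the chosen route accepts a hindered coupling that A8 avoids, but settles the aldehyde position early on a simple ester, before the rings are joined, and never handles an open-chain polyketone such as A8.

Key step: step 2

## Route

Remark on the chemistry: 4, 5 and 6 contain sp3 stereocentres that form without control and are all removed on aromatisation. They are drawn without configuration, and 5 is drawn as the triketo tautomer although it should exist largely as an enol.

**Step 1**
Reactants: 1 hexane-3,4-dione
Product: 2 (Z)-4-(benzyloxy)hex-4-en-3-one
Conditions: BnBr (1.2 equiv), Cs2CO3 (1.5 equiv), DMF, 0 °C → rt, 1 added slowly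
Reagents that add atoms: benzyl bromide, BrCc1ccccc1
Why: Williamson-type O-alkylation of the mono-enolate of an α-diketone; the oxido group sits on the α-carbon of an enone, which damps carbon nucleophilicity, and the caesium counter-ion in DMF favours attack through oxygen; slow addition keeps free dione away from its enolate; the Z isomer (methyl trans to the propanoyl group) should prevail, and the geometry has no consequence later.

**Step 2**
Reactants: 2 (Z)-4-(benzyloxy)hex-4-en-3-one; 3 dimethyl malonate
Product: 5 methyl 5-(benzyloxy)-3,6-dimethyl-2,4-dioxocyclohexane-1-carboxylate (enolized diastereomer mixture), via Michael adduct 4 (not isolated)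
Conditions: NaOMe (1.2 equiv), MeOH, reflux; then 1 M HCl, 0 °C
Reagents that add atoms: none
Why: Methoxide deprotonates 3, and the malonate anion adds to C5 of 2 (the β-carbon), which makes the B1–B2 bond and gives 4 as its ketone enolate. Proton transfer moves the charge to the α'-methylene of the ethyl ketone, and this enolate attacks one malonate ester carbonyl; loss of methoxide makes the B5–B6 bond. The closure is a 6-(enolendo)-exo-trig Dieckmann-type Claisen condensation, and the closest known reaction is the Michael–Claisen annulation of malonates with alkenyl ketones that gives dihydroresorcinol carboxylates. Every step before the last is reversible, and the cyclic 1,3-dione is deprotonated by methoxide as it forms, so its stabilised enolate pulls the equilibria forward. Regiochemistry is secured by the substrate: the only other enolisable carbon beside the ketone of 4 is the benzyloxy carbon, whose attack on an ester would give a four-membered ring, and the malonate is by far the more acidic partner, so conjugate addition comes before any acylation. The stereocentres at B1, B2 and B3 (and B5 in the keto form) are not controlled and need not be, because all four carbons become sp2 in step 3. The selectivity the step does need is conjugate over carbonyl addition, which the soft, stabilised malonate anion under reversible conditions provides; the α-benzyloxy group makes the β-carbon less electrophilic than in a plain enone, so a long reflux should be expected.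

**Step 3**
Reactants: 5 methyl 5-(benzyloxy)-3,6-dimethyl-2,4-dioxocyclohexane-1-carboxylate
Product: 7 methyl 5-(benzyloxy)-2,4-dihydroxy-3,6-dimethylbenzoate, via bromo keto ester 6 (not isolated)
Conditions: CuBr2 (2.1 equiv), EtOAc/CHCl3 (1:1), 50 °C; filter, evaporate; then Li2CO3, DMF, 60 °C
Reagents that add atoms: none
Why: Halogenation–dehydrohalogenation of a dihydroresorcinol: only the B6 ketone and the ester can chelate divalent copper (the two ring ketones cannot), which should place bromine on B1; base then removes HBr across B1–B2 through the dione enolate, and the cyclohexadienone tautomerises to the resorcinol; ring B has no free position for over-bromination, and the carbonate keeps the benzyl ether away from hot acid.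

**Step 4**
Reactants: 7 methyl 5-(benzyloxy)-2,4-dihydroxy-3,6-dimethylbenzoate
Product: 8 methyl 5-(benzyloxy)-2,4-bis(methoxymethoxy)-3,6-dimethylbenzoate
Conditions: NaH (2.5 equiv), MOMCl (2.5 equiv), DMF, 0 °C → rt
Reagents that add atoms: chloromethyl methyl ether, COCCl
Why: Phenoxide O-alkylation; NaH is needed because the B6 hydroxyl is hydrogen-bonded to the ester, and the fully substituted ring leaves no carbon for C-alkylation.

**Step 5**
Reactants: 8 methyl 5-(benzyloxy)-2,4-bis(methoxymethoxy)-3,6-dimethylbenzoate
Product: 9 methyl 5-hydroxy-2,4-bis(methoxymethoxy)-3,6-dimethylbenzoate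
Conditions: H2 (1 atm), Pd/C, EtOAc, rt
Reagents that add atoms: none
Why: Hydrogenolysis of an aryl benzyl ether over palladium on carbon; the MOM acetals and the methyl ester are inert, so only the B3 oxygen is set free.

**Step 6**
Reactants: 10 methyl orsellinate (methyl 2,4-dihydroxy-6-methylbenzoate)
Product: 11 methyl 3-formyl-2,4-dihydroxy-6-methylbenzoate
Conditions: Cl2CHOMe (1.2 equiv), TiCl4 (2.5 equiv), CH2Cl2, −20 → 0 °C; then 1 M HCl
Reagents that add atoms: dichloromethyl methyl ether, COC(Cl)Cl; water, O
Why: Rieche formylation: the titanium phenoxides direct the electrophile ortho, and C3 of 10 is ortho to both oxygens and the most electron-rich carbon, so the 3-formyl isomer should predominate over the 5-formyl isomer, which would be removed by crystallisation or chromatography at this early stage.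

**Step 7**
Reactants: 11 methyl 3-formyl-2,4-dihydroxy-6-methylbenzoate
Product: 12 methyl 3-formyl-2,4-bis(methoxymethoxy)-6-methylbenzoate
Conditions: NaH (2.5 equiv), MOMCl (2.5 equiv), DMF, 0 °C → rt
Reagents that add atoms: chloromethyl methyl ether, COCCl
Why: Double phenoxide alkylation; both hydroxyls are hydrogen-bonded to carbonyl groups, hence NaH and not an amine base, and the aldehyde has no α-hydrogen and tolerates the conditions.

**Step 8**
Reactants: 12 methyl 3-formyl-2,4-bis(methoxymethoxy)-6-methylbenzoate
Product: 13 3-formyl-2,4-bis(methoxymethoxy)-6-methylbenzoic acid
Conditions: KOH (10 equiv), MeOH/H2O (4:1), 65 °C; then 1 M HCl to pH 4, 0 °C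
Reagents that add atoms: potassium hydroxide, [K+].[OH-]
Why: Saponification (BAc2) of a di-ortho-substituted benzoate, which needs excess hydroxide and heat; the aldehyde is non-enolisable and shielded by two ortho acetals, which should hold back Cannizzaro disproportionation, and cold acidification to pH 4 spares the MOM ethers.

**Step 9**
Reactants: 13 3-formyl-2,4-bis(methoxymethoxy)-6-methylbenzoic acid; 9 methyl 5-hydroxy-2,4-bis(methoxymethoxy)-3,6-dimethylbenzoate
Product: 15 methyl 5-{[3-formyl-2,4-bis(methoxymethoxy)-6-methylbenzoyl]oxy}-2,4-bis(methoxymethoxy)-3,6-dimethylbenzoate, via acid chloride 14 (not isolated)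
Conditions: Me2C=C(Cl)NMe2 (1.1 equiv), CH2Cl2, 0 °C → rt; then 9, NaH (1.1 equiv), THF, 0 °C → rt
Reagents that add atoms: none
Why: Acid chloride formation with an α-chloroenamine is neutral, so no HCl is formed that would cleave the acetals; the small, reactive acyl chloride is then attacked by the preformed sodium phenoxide of 9 (acylation of a hindered phenoxide by a hindered aroyl chloride), and since B4–O and B6–O are masked only B3–O can be acylated.

**Step 10**
Reactants: 15 methyl 5-{[3-formyl-2,4-bis(methoxymethoxy)-6-methylbenzoyl]oxy}-2,4-bis(methoxymethoxy)-3,6-dimethylbenzoate
Product: 16 methyl 5-[(3-formyl-2,4-dihydroxy-6-methylbenzoyl)oxy]-2,4-dihydroxy-3,6-dimethylbenzoate (target)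
Conditions: 3 M HCl (aq)/THF (1:4), 40 °C
Reagents that add atoms: none
Why: Acid hydrolysis of four MOM acetals; three are ortho to a carbonyl group and should cleave readily, and the B4 acetal sets the temperature; the medium is alcohol-free because salicylate-type aryl esters are prone to alcoholysis, and acid avoids the base-promoted acyl shift from B3–O to B4–O.

## Compound list

1 | hexane-3,4-dione | CCC(=O)C(=O)CC | starting material
2 | (Z)-4-(benzyloxy)hex-4-en-3-one | CCC(=O)/C(OCc1ccccc1)=C/C | intermediate
3 | dimethyl malonate | COC(=O)CC(=O)OC | starting material
4 | dimethyl 2-[3-(benzyloxy)-4-oxohexan-2-yl]propanedioate (diastereomer mixture) | COC(=O)C(C(=O)OC)C(C)C(OCc1ccccc1)C(=O)CC | intermediate (not isolated)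
5 | methyl 5-(benzyloxy)-3,6-dimethyl-2,4-dioxocyclohexane-1-carboxylate (diastereomer mixture, enolized) | COC(=O)C1C(C)C(OCc2ccccc2)C(=O)C(C)C1=O | intermediate
6 | methyl 5-(benzyloxy)-1-bromo-3,6-dimethyl-2,4-dioxocyclohexane-1-carboxylate (diastereomer mixture) | COC(=O)C1(Br)C(C)C(OCc2ccccc2)C(=O)C(C)C1=O | intermediate (not isolated)
7 | methyl 5-(benzyloxy)-2,4-dihydroxy-3,6-dimethylbenzoate | COC(=O)c1c(C)c(OCc2ccccc2)c(O)c(C)c1O | intermediate
8 | methyl 5-(benzyloxy)-2,4-bis(methoxymethoxy)-3,6-dimethylbenzoate | COC(=O)c1c(C)c(OCc2ccccc2)c(OCOC)c(C)c1OCOC | intermediate
9 | methyl 5-hydroxy-2,4-bis(methoxymethoxy)-3,6-dimethylbenzoate | COC(=O)c1c(C)c(O)c(OCOC)c(C)c1OCOC | intermediate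
10 | methyl orsellinate (methyl 2,4-dihydroxy-6-methylbenzoate) | COC(=O)c1c(C)cc(O)cc1O | starting material
11 | methyl 3-formyl-2,4-dihydroxy-6-methylbenzoate | COC(=O)c1c(C)cc(O)c(C=O)c1O | intermediate
12 | methyl 3-formyl-2,4-bis(methoxymethoxy)-6-methylbenzoate | COC(=O)c1c(C)cc(OCOC)c(C=O)c1OCOC | intermediate
13 | 3-formyl-2,4-bis(methoxymethoxy)-6-methylbenzoic acid | OC(=O)c1c(C)cc(OCOC)c(C=O)c1OCOC | intermediate
14 | 3-formyl-2,4-bis(methoxymethoxy)-6-methylbenzoyl chloride | ClC(=O)c1c(C)cc(OCOC)c(C=O)c1OCOC | intermediate (not isolated)
15 | methyl 5-{[3-formyl-2,4-bis(methoxymethoxy)-6-methylbenzoyl]oxy}-2,4-bis(methoxymethoxy)-3,6-dimethylbenzoate | COC(=O)c1c(C)c(OC(=O)c2c(C)cc(OCOC)c(C=O)c2OCOC)c(OCOC)c(C)c1OCOC | intermediate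
16 | methyl 5-[(3-formyl-2,4-dihydroxy-6-methylbenzoyl)oxy]-2,4-dihydroxy-3,6-dimethylbenzoate | COC(=O)c1c(C)c(OC(=O)c2c(C)cc(O)c(C=O)c2O)c(O)c(C)c1O | target

## Step count and least certain steps

Total: 10 steps. Longest linear sequence: 7 steps (steps 1, 2, 3, 4, 5, 9, 10, from 1). The ring A branch is steps 6 to 8.

**Step 2 (the step that carries the strategy).**
- What may go wrong: the benzyloxy group feeds electron density into the β-carbon, so conjugate addition may be slow or may revert. Base-induced self-condensation of 2 through its ethyl ketone enolate could then take over.
- Fallback (the B3 oxygen is introduced after the annulation instead of before): it sets out from 3 and returns at 9. 3 is annulated in the same way (NaOMe, MeOH, reflux) with commercial (E)-hex-4-en-3-one, a normal Michael acceptor without α-oxygen. This passes through dimethyl 2-(4-oxohexan-2-yl)propanedioate F1 to methyl 3,6-dimethyl-2,4-dioxocyclohexane-1-carboxylate F2. Dehydrogenation over Pd/C in refluxing mesitylene (no benzyl ether is present here) gives methyl 2,4-dihydroxy-3,6-dimethylbenzoate F3. Rieche formylation (Cl2CHOMe, TiCl4) can only strike the one free ring position, B3, and gives methyl 5-formyl-2,4-dihydroxy-3,6-dimethylbenzoate F4. NaH and MOMCl give methyl 5-formyl-2,4-bis(methoxymethoxy)-3,6-dimethylbenzoate F5. Baeyer–Villiger oxidation with mCPBA (NaHCO3 buffer), in which the electron-rich aryl group migrates, gives methyl 5-(formyloxy)-2,4-bis(methoxymethoxy)-3,6-dimethylbenzoate F6. K2CO3 in MeOH removes the formate and gives 9.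

**Step 3.**
- What may go wrong: halogen entering at B5 or B3 instead of B1, and acid-induced loss of the benzyl group from B3, which would erase the difference between the B3 and B4 oxygens.
- Fallback (selenoxide elimination in place of halogenation–dehydrohalogenation): from 5, back at 7. 5 is converted into its dianion with LiN(iPr)2 (2.2 equiv, THF, −78 °C). The second, more reactive carbanion is at B1 and is selenenylated by PhSeBr to give methyl 5-(benzyloxy)-3,6-dimethyl-2,4-dioxo-1-(phenylselanyl)cyclohexane-1-carboxylate F7. H2O2 (CH2Cl2, pyridine, 0 °C) gives methyl 5-(benzyloxy)-3,6-dimethyl-2,4-dioxo-1-(phenylseleninyl)cyclohexane-1-carboxylate F8. Its only β-hydrogen is on B2, so syn elimination can only form the B1=B2 double bond, and tautomerisation gives 7 without acid or halide.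

**Step 1.**
- What may go wrong: C-benzylation, or aldol-type self-condensation of the electrophilic dione with its own enolate under base.
- Fallback (acid-catalysed condensation with the alcohol instead of enolate alkylation): from 1, back at 2, with no new compound. 1 is heated with benzyl alcohol and catalytic TsOH in toluene with azeotropic removal of water. Hemiketal formation, loss of water and loss of the α-proton should give 2 with no enolate present.

**Step 9.**
- What may go wrong: slow acylation because both partners are di-ortho-substituted, and decay of 14 before it is used, through attack of its ortho acetal oxygen on the acyl chloride.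
- Fallback (a less hindered acid without an ortho acetal, coupled with a carbodiimide): from 11 and 9, back at 16. Only the less hindered, more acidic C4 hydroxyl of 11 is protected (MOMCl, iPr2NEt, CH2Cl2, 0 °C), giving methyl 3-formyl-2-hydroxy-4-(methoxymethoxy)-6-methylbenzoate F9. Saponification as in step 8 gives 3-formyl-2-hydroxy-4-(methoxymethoxy)-6-methylbenzoic acid F10; its remaining hydroxyl is held in a hydrogen bond between two carbonyl groups and should not self-acylate. Steglich coupling with 9 (dicyclohexylcarbodiimide, catalytic 4-(dimethylamino)pyridine, CH2Cl2) gives methyl 5-{[3-formyl-2-hydroxy-4-(methoxymethoxy)-6-methylbenzoyl]oxy}-2,4-bis(methoxymethoxy)-3,6-dimethylbenzoate F11. The conditions of step 10 then give 16.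

**Step 8.**
- What may go wrong: incomplete hydrolysis of the hindered ester, or disproportionation of the aldehyde when the conditions are forced.
- Fallback (cleavage of the O–CH3 bond instead of attack at the acyl carbon): from 12, back at 13, with no new compound. NaSEt in DMF at 80 °C attacks the unhindered ester methyl group in an SN2 reaction and releases the carboxylate of 13. The acetals are inert to thiolate, and its addition to the aldehyde is reversible.

## Further compounds

F1 | step 2 | dimethyl 2-(4-oxohexan-2-yl)propanedioate | COC(=O)C(C(=O)OC)C(C)CC(=O)CC
F2 | step 2 | methyl 3,6-dimethyl-2,4-dioxocyclohexane-1-carboxylate | COC(=O)C1C(C)CC(=O)C(C)C1=O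
F3 | step 2 | methyl 2,4-dihydroxy-3,6-dimethylbenzoate | COC(=O)c1c(C)cc(O)c(C)c1O
F4 | step 2 | methyl 5-formyl-2,4-dihydroxy-3,6-dimethylbenzoate | COC(=O)c1c(C)c(C=O)c(O)c(C)c1O
F5 | step 2 | methyl 5-formyl-2,4-bis(methoxymethoxy)-3,6-dimethylbenzoate | COC(=O)c1c(C)c(C=O)c(OCOC)c(C)c1OCOC
F6 | step 2 | methyl 5-(formyloxy)-2,4-bis(methoxymethoxy)-3,6-dimethylbenzoate | COC(=O)c1c(C)c(OC=O)c(OCOC)c(C)c1OCOC
F7 | step 3 | methyl 5-(benzyloxy)-3,6-dimethyl-2,4-dioxo-1-(phenylselanyl)cyclohexane-1-carboxylate | COC(=O)C1([Se]c2ccccc2)C(C)C(OCc2ccccc2)C(=O)C(C)C1=O
F8 | step 3 | methyl 5-(benzyloxy)-3,6-dimethyl-2,4-dioxo-1-(phenylseleninyl)cyclohexane-1-carboxylate | COC(=O)C1([Se](=O)c2ccccc2)C(C)C(OCc2ccccc2)C(=O)C(C)C1=O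
F0 | step 1 | none | none
F9 | step 9 | methyl 3-formyl-2-hydroxy-4-(methoxymethoxy)-6-methylbenzoate | COC(=O)c1c(C)cc(OCOC)c(C=O)c1O
F10 | step 9 | 3-formyl-2-hydroxy-4-(methoxymethoxy)-6-methylbenzoic acid | OC(=O)c1c(C)cc(OCOC)c(C=O)c1O
F11 | step 9 | methyl 5-{[3-formyl-2-hydroxy-4-(methoxymethoxy)-6-methylbenzoyl]oxy}-2,4-bis(methoxymethoxy)-3,6-dimethylbenzoate | COC(=O)c1c(C)c(OC(=O)c2c(C)cc(OCOC)c(C=O)c2O)c(OCOC)c(C)c1OCOC
F0 | step 8 | none | none
A1 | alternative 1 | methyl 4-(benzyloxy)-2-(tert-butyldimethylsilyloxy)-5-hydroxy-3,6-dimethylbenzoate | COC(=O)c1c(C)c(O)c(OCc2ccccc2)c(C)c1O[Si](C)(C)C(C)(C)C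
A2 | alternative 1 | 4-(benzyloxy)-3-methyl-2-(tert-butyldimethylsilyloxy)furan | Cc1c(O[Si](C)(C)C(C)(C)C)occ1OCc1ccccc1
A3 | alternative 1 | methyl but-2-ynoate | CC#CC(=O)OC
A4 | alternative 2 | benzyl 3-(dimethoxymethyl)-2-hydroxy-6-methyl-4-(triisopropylsilyloxy)benzoate | O=C(OCc1ccccc1)c1c(C)cc(O[Si](C(C)C)(C(C)C)C(C)C)c(C(OC)OC)c1O
A5 | alternative 2 | benzyl (E)-5-diazo-3-methyl-4-oxopent-2-enoate | [N-]=[N+]=CC(=O)/C(C)=C/C(=O)OCc1ccccc1
A6 | alternative 2 | (3,3-dimethoxyprop-1-yn-1-yl)oxy-tri(propan-2-yl)silane | COC(OC)C#CO[Si](C(C)C)(C(C)C)C(C)C
A7 | alternative 3 | methyl 2,4-bis(benzyloxy)-5-(2,4-dihydroxy-6-methylbenzoyloxy)-3,6-dimethylbenzoate | COC(=O)c1c(C)c(OC(=O)c2c(C)cc(O)cc2O)c(OCc2ccccc2)c(C)c1OCc1ccccc1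
A8 | alternative 3 | methyl 2,4-bis(benzyloxy)-3,6-dimethyl-5-[(3,5,7-trioxooctanoyl)oxy]benzoate | COC(=O)c1c(C)c(OC(=O)CC(=O)CC(=O)CC(C)=O)c(OCc2ccccc2)c(C)c1OCc1ccccc1
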